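The indane is cut at C2–C3. One enantioselective dirhodium-carbene C–H insertion makes this bond, closes the five-membered ring and sets both cis benzylic stereocentres. It exploits the C2 methylene of an (E)-1,3-diarylpropen-2-yl arm on ring A: this CH2 is allylic to C1=C8, benzylic to an aryl ring and 1,5 to the diazo carbon C3, while C1 stays sp2. The precursor, a diaryldiazomethane, is built by a geometry-retaining Suzuki coupling; its phenols are then changed from methyl to silyl ethers, so no ether C–H lies near the carbene at C4 and the all-cis ketone, set by syn-hydroboration, is freed by buffered fluoride.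

Key step: step 9

Remark (numbering and abbreviations): indane numbering of the target is used throughout. C1 carries the aroyl group, C2 and C3 the aryl groups, ring A is the benzo ring (C3a, C4–C7, C7a; oxygens on C4 and C6), and C8 is the exocyclic carbon on C1. TBS = tert-butyldimethylsilyl; Rh2(R-PTAD)4 = dirhodium tetrakis[(R)-N-phthaloyl-(1-adamantyl)glycinate].
Assumption (catalyst): Rh2(R-PTAD)4 is taken to give the (2S,3R) series; if the sense of induction proves opposite, Rh2(S-PTAD)4 is used in exactly the same way.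
Assumption (supply): aldehyde 5 and Grignard solution 6 are purchased; 5 is otherwise one Vilsmeier formylation away from 1-bromo-3,5-dimethoxybenzene.

Step 1
Reactants: 1 4-ethynylanisole; 2 4-methoxybenzyl chloride
Product: 3 1,3-bis(4-methoxyphenyl)prop-1-yne
Conditions: PdCl2(MeCN)2 (2 mol%), XPhos (6 mol%), Cs2CO3, THF, 65 °C
Reagents that add atoms: none
Why: Copper-free Sonogashira-type alkynylation (Heck alkynylation) of a benzylic chloride: XPhos-ligated zerovalent palladium inserts into the C–Cl bond and the acetylide couples at sp3 carbon, the weak heterogeneous base in THF leaving the propargylic CH2 of the electron-rich product unisomerised.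

Step 2
Reactants: 3 1,3-bis(4-methoxyphenyl)prop-1-yne
Product: 4 (Z)-2-[1,3-bis(4-methoxyphenyl)prop-1-en-2-yl]-4,4,5,5-tetramethyl-1,3,2-dioxaborolane (boron trans to the anisyl group on the alkene)
Conditions: CuCl (5 mol%), P(p-tol)3 (6 mol%), NaOt-Bu (5 mol%), B2pin2, MeOH, THF, rt
Reagents that add atoms: bis(pinacolato)diboron, CC1(C)OB(OC1(C)C)B1OC(C)(C)C(C)(C)O1
Why: Copper-catalysed borylcupration–protonation (formal syn-hydroboration) of an aryl/alkyl alkyne: the Cu–Bpin species adds syn with copper on the aryl-bearing carbon and boron on the benzyl-bearing one, and methanolysis of the C–Cu bond with retention gives the single isomer in which boron is trans to the anisyl group.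

Step 3
Reactants: 5 2-bromo-4,6-dimethoxybenzaldehyde; 6 3,5-dimethoxyphenylmagnesium chloride
Product: 7 (2-bromo-4,6-dimethoxyphenyl)(3,5-dimethoxyphenyl)methanol (racemic)
Conditions: THF, 0 °C to rt; aq. NH4Cl
Reagents that add atoms: none
Why: Grignard 1,2-addition to an aromatic aldehyde, which the aryl bromide survives at 0 °C; the carbinol centre is formed racemic and disappears in step 4.

Step 4
Reactants: 7 (2-bromo-4,6-dimethoxyphenyl)(3,5-dimethoxyphenyl)methanol
Product: 8 (2-bromo-4,6-dimethoxyphenyl)(3,5-dimethoxyphenyl)methanone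
Conditions: Dess–Martin periodinane, CH2Cl2, rt
Reagents that add atoms: none
Why: Dess–Martin oxidation of a secondary diaryl carbinol to the benzophenone under neutral conditions that leave the aryl bromide and the ethers untouched.

Step 5
Reactants: 8 (2-bromo-4,6-dimethoxyphenyl)(3,5-dimethoxyphenyl)methanone; 4 (Z)-alkenylboronate
Product: 9 {2-[(E)-1,3-bis(4-methoxyphenyl)prop-1-en-2-yl]-4,6-dimethoxyphenyl}(3,5-dimethoxyphenyl)methanone
Conditions: Pd(OAc)2 (3 mol%), SPhos (6 mol%), K3PO4, toluene/H2O, 80 °C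
Reagents that add atoms: none
Why: Suzuki–Miyaura coupling of an ortho-acyl aryl bromide (fast oxidative addition) with an alkenylboronate proceeds with retention at the alkene, so ring A ends up trans to the C8 aryl group (E) and the acidic diarylallyl CH2 never meets an organolithium or strong base.

Step 6
Reactants: 9 pentamethoxy keto-alkene
Product: 10 {2-[(E)-1,3-bis(4-hydroxyphenyl)prop-1-en-2-yl]-4,6-dihydroxyphenyl}(3,5-dihydroxyphenyl)methanone
Conditions: BBr3, CH2Cl2, −78 °C to rt; ice/aq. NaHCO3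
Reagents that add atoms: none
Why: BBr3 cleavage of aryl methyl ethers (O–B complexation, bromide attack on methyl) is carried out here, before any stereocentre exists, on a robust ketone; aprotic conditions and a cold bicarbonate quench avoid protonation of the aryl-substituted alkene.

Step 7
Reactants: 10 pentaphenol ketone
Product: 11 hydrazone of 10 (C=N–NH2 at C3; either C=N isomer)
Conditions: N2H4·H2O, AcOH, EtOH, 80 °C, argon
Reagents that add atoms: hydrazine (as hydrate), NN
Why: Hydrazone condensation, helped by the hydrogen-bonded ortho hydroxyl and buffered with acetic acid so that the phenols stay un-ionised and the carbonyl electrophilic; free phenols tolerate hydrazine (silyl ethers would not), and either C=N isomer gives the same diazo compound.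

Step 8
Reactants: 11 pentaphenol hydrazone
Product: 12 penta-O-TBS ether of hydrazone 11
Conditions: TBSCl, imidazole, DMAP (cat.), DMF, rt to 40 °C; aq. NH4Cl
Reagents that add atoms: tert-butyldimethylsilyl chloride, CC(C)(C)[Si](C)(C)Cl
Why: Corey silylation (TBSCl/imidazole) of the five acidic phenols, much faster than reaction at the weakly nucleophilic hydrazone NH2 (any N–Si bond is hydrolysed on work-up); it leaves no free O–H to protonate the diazo compound and no ether C–H in a 1,5 relationship to C3.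

Step 9
Reactants: 12 penta-O-TBS hydrazone
Product: 14 (E)-(2S,3R)-penta-O-TBS cis-2,3-diaryl-1-benzylideneindane, via diaryldiazomethane 13 (not isolated)
Conditions: MnO2, CH2Cl2, 0 °C; filter; then Rh2(R-PTAD)4 (1 mol%), CH2Cl2, −20 to 0 °C, slow addition
Reagents that add atoms: none
Why: MnO2 dehydrogenates hydrazone 12 to diaryldiazomethane 13, which is fed cold to Rh2(R-PTAD)4; the dirhodium tetracarboxylate (divalent rhodium) expels N2 and the donor/donor carbene at C3 inserts into a C2–H bond in one concerted, asynchronous step in which hydride shift towards C3 runs ahead of C–C bond formation. The closest known reaction type is the dirhodium-catalysed intramolecular C–H insertion of diaryl carbenes that delivers cis-2,3-disubstituted dihydrobenzofurans, indolines and indanes. The five-membered ring C1–C2–C3–C3a–C7a closes by 1,5-insertion, C3 bonding to the carbon four bonds away, whereas addition across C1=C8 is excluded because the cyclopropane would lie in a benzo-fused bicyclo[2.1.0]pentane. C2 and C3 arise together: their cis relationship is inherent in the compact insertion transition state, which keeps the shifting hydrogen and the new C–C bond on one face, and the absolute configuration is dictated by the chiral pocket of the phthalimido-adamantylglycinate ligands. The step needs site selectivity for C2–H, secured because this bond is secondary, allylic to C1=C8 and benzylic to an oxygenated aryl ring (the most hydridic C–H within reach), because the C4 oxygen carries a silyl group whose nearest C–H bonds are 1,6 to C3 and not hydridic, and because sp2 C1 offers neither a C–H bond nor a stereocentre. Consuming 13 at −20 to 0 °C as it is added also leaves no time for thermal 8π electrocyclisation of the diazo group onto the alkene or for azine formation.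

Step 10
Reactants: 14 penta-O-TBS cis-benzylideneindane
Product: 16 all-cis (1R,2R,3R,αR) penta-O-TBS carbinol, via C8 alkylborane 15 (not isolated)
Conditions: BH3·THF, THF, 0 °C to rt; then aq. NaOAc, 30% H2O2, 0 °C to rt
Reagents that add atoms: hydrogen peroxide, OO (oxygen at C8 of 16); borane–tetrahydrofuran, B.C1CCOC1 (boron of 15 only)
Why: Brown hydroboration–oxidation: boron adds to the less substituted C8 and hydrogen to C1 in a syn four-centre addition on the face opposite the cis aryl groups at C2 and C3, which fixes C1 with its C8 substituent cis to both aryls (all-cis), and oxidation of the C–B bond with retention under acetate buffering spares the aryl silyl ethers; the C8 centre is removed in step 11.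

Step 11
Reactants: 16 all-cis penta-O-TBS carbinol
Product: 17 all-cis (1R,2R,3R) penta-O-TBS ketone
Conditions: Dess–Martin periodinane, NaHCO3, CH2Cl2, 0 °C
Reagents that add atoms: none
Why: Dess–Martin oxidation of the secondary benzylic carbinol under bicarbonate buffering forms the ketone without enolising conditions, so the thermodynamically disfavoured cis configuration at C1 is retained.

Step 12
Reactants: 17 all-cis penta-O-TBS ketone
Product: 18 (4-hydroxyphenyl)[(1R,2R,3R)-3-(3,5-dihydroxyphenyl)-4,6-dihydroxy-2-(4-hydroxyphenyl)-2,3-dihydro-1H-inden-1-yl]methanone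
Conditions: HF·pyridine, pyridine, THF, 0 °C to rt
Reagents that add atoms: none
Why: Fluoride-driven cleavage of the five aryl silyl ethers (Si–F bond formation) with pyridine-buffered HF·pyridine is neither basic enough to epimerise C1 through the enolate nor acidic enough to promote Friedel–Crafts attack of the cis C3 resorcinol ring on C8.

Compound list
1 | 4-ethynylanisole | COc1ccc(cc1)C#C | starting material
2 | 4-methoxybenzyl chloride | COc1ccc(CCl)cc1 | starting material
3 | 1,3-bis(4-methoxyphenyl)prop-1-yne | COc1ccc(cc1)C#CCc1ccc(OC)cc1 | intermediate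
4 | (Z)-2-[1,3-bis(4-methoxyphenyl)prop-1-en-2-yl]-4,4,5,5-tetramethyl-1,3,2-dioxaborolane | COc1ccc(cc1)/C=C(/B1OC(C)(C)C(C)(C)O1)Cc1ccc(OC)cc1 | intermediate
5 | 2-bromo-4,6-dimethoxybenzaldehyde | COc1cc(Br)c(C=O)c(OC)c1 | starting material
6 | 3,5-dimethoxyphenylmagnesium chloride (THF solution) | COc1cc(OC)cc([Mg]Cl)c1 | starting material
7 | (2-bromo-4,6-dimethoxyphenyl)(3,5-dimethoxyphenyl)methanol, racemic | COc1cc(Br)c(C(O)c2cc(OC)cc(OC)c2)c(OC)c1 | intermediate
8 | (2-bromo-4,6-dimethoxyphenyl)(3,5-dimethoxyphenyl)methanone | COc1cc(Br)c(C(=O)c2cc(OC)cc(OC)c2)c(OC)c1 | intermediate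
9 | {2-[(E)-1,3-bis(4-methoxyphenyl)prop-1-en-2-yl]-4,6-dimethoxyphenyl}(3,5-dimethoxyphenyl)methanone | COc1ccc(cc1)/C=C(/c1cc(OC)cc(OC)c1C(=O)c1cc(OC)cc(OC)c1)Cc1ccc(OC)cc1 | intermediate
10 | {2-[(E)-1,3-bis(4-hydroxyphenyl)prop-1-en-2-yl]-4,6-dihydroxyphenyl}(3,5-dihydroxyphenyl)methanone | Oc1ccc(cc1)/C=C(/c1cc(O)cc(O)c1C(=O)c1cc(O)cc(O)c1)Cc1ccc(O)cc1 | intermediate
11 | hydrazone of 10 (N-unsubstituted, either C=N isomer) | Oc1ccc(cc1)/C=C(/c1cc(O)cc(O)c1C(=NN)c1cc(O)cc(O)c1)Cc1ccc(O)cc1 | intermediate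
12 | penta-O-TBS ether of hydrazone 11 | CC(C)(C)[Si](C)(C)Oc1ccc(cc1)/C=C(/c1cc(O[Si](C)(C)C(C)(C)C)cc(O[Si](C)(C)C(C)(C)C)c1C(=NN)c1cc(O[Si](C)(C)C(C)(C)C)cc(O[Si](C)(C)C(C)(C)C)c1)Cc1ccc(O[Si](C)(C)C(C)(C)C)cc1 | intermediate
13 | {2-[(E)-1,3-bis(4-TBSO-phenyl)prop-1-en-2-yl]-4,6-bis(TBSO)phenyl}[3,5-bis(TBSO)phenyl]diazomethane | CC(C)(C)[Si](C)(C)Oc1ccc(cc1)/C=C(/c1cc(O[Si](C)(C)C(C)(C)C)cc(O[Si](C)(C)C(C)(C)C)c1C(=[N+]=[N-])c1cc(O[Si](C)(C)C(C)(C)C)cc(O[Si](C)(C)C(C)(C)C)c1)Cc1ccc(O[Si](C)(C)C(C)(C)C)cc1 | intermediate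
14 | (E)-(2S,3R)-3-[3,5-bis(TBSO)phenyl]-4,6-bis(TBSO)-1-[4-(TBSO)benzylidene]-2-[4-(TBSO)phenyl]-2,3-dihydro-1H-indene (C2 and C3 aryl groups cis; C8 aryl on the C2 side) | CC(C)(C)[Si](C)(C)Oc1ccc(cc1)/C=C1/c2cc(O[Si](C)(C)C(C)(C)C)cc(O[Si](C)(C)C(C)(C)C)c2[C@@H](c2cc(O[Si](C)(C)C(C)(C)C)cc(O[Si](C)(C)C(C)(C)C)c2)[C@H]1c1ccc(O[Si](C)(C)C(C)(C)C)cc1 | intermediate
15 | C8 alkylborane from 14 (BH2 on C8, new H on C1, both on the face opposite the C2/C3 aryl groups) | CC(C)(C)[Si](C)(C)Oc1ccc(cc1)[C@H](B)[C@H]1c2cc(O[Si](C)(C)C(C)(C)C)cc(O[Si](C)(C)C(C)(C)C)c2[C@@H](c2cc(O[Si](C)(C)C(C)(C)C)cc(O[Si](C)(C)C(C)(C)C)c2)[C@H]1c1ccc(O[Si](C)(C)C(C)(C)C)cc1 | intermediate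
16 | (R)-[4-(TBSO)phenyl]{(1R,2R,3R)-3-[3,5-bis(TBSO)phenyl]-4,6-bis(TBSO)-2-[4-(TBSO)phenyl]-2,3-dihydro-1H-inden-1-yl}methanol (all-cis ring) | CC(C)(C)[Si](C)(C)Oc1ccc(cc1)[C@H](O)[C@H]1c2cc(O[Si](C)(C)C(C)(C)C)cc(O[Si](C)(C)C(C)(C)C)c2[C@@H](c2cc(O[Si](C)(C)C(C)(C)C)cc(O[Si](C)(C)C(C)(C)C)c2)[C@H]1c1ccc(O[Si](C)(C)C(C)(C)C)cc1 | intermediate
17 | [4-(TBSO)phenyl]{(1R,2R,3R)-3-[3,5-bis(TBSO)phenyl]-4,6-bis(TBSO)-2-[4-(TBSO)phenyl]-2,3-dihydro-1H-inden-1-yl}methanone (all-cis ring) | CC(C)(C)[Si](C)(C)Oc1ccc(cc1)C(=O)[C@H]1c2cc(O[Si](C)(C)C(C)(C)C)cc(O[Si](C)(C)C(C)(C)C)c2[C@@H](c2cc(O[Si](C)(C)C(C)(C)C)cc(O[Si](C)(C)C(C)(C)C)c2)[C@H]1c1ccc(O[Si](C)(C)C(C)(C)C)cc1 | intermediate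
18 | (4-hydroxyphenyl)[(1R,2R,3R)-3-(3,5-dihydroxyphenyl)-4,6-dihydroxy-2-(4-hydroxyphenyl)-2,3-dihydro-1H-inden-1-yl]methanone | O=C(c1ccc(O)cc1)[C@H]1c2cc(O)cc(O)c2[C@@H](c2cc(O)cc(O)c2)[C@H]1c1ccc(O)cc1 | target

Total step count: 12. Longest linear sequence: 10 (steps 3–12 from 5, or steps 1, 2 and 5–12 from 1).

Steps most likely to fail

1. Step 9. The chiral catalyst may discriminate the two enantiotopic C2 hydrogens insufficiently, so that the cis ring closure proceeds but with low enantiomeric purity. The fallback changes the source of absolute configuration from catalyst control to resolution. It sets out from 12: the same MnO2 oxidation via 13 is followed by insertion with achiral Rh2(OAc)4, which should give the racemic cis product, that is 14 together with its (2R,3S) enantiomer ent-14 F1. The two are separated by preparative supercritical-fluid chromatography on a chiral stationary phase, and the route is rejoined at 14.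

2. Step 8. Silylation may stop short at the hindered, hydrogen-bonded C4 hydroxyl or spill onto the hydrazone nitrogen; a residual phenol would protonate the diazo compound in step 9. The fallback keeps the methyl ethers through the ring closure and exchanges them afterwards, with no hydrazone present. It sets out from 9: condensation with N2H4·H2O (AcOH, n-BuOH, 110 °C) should give the pentamethoxy hydrazone F2. MnO2 oxidation to the pentamethoxy diaryldiazomethane F3 and insertion with Rh2(R-PTAD)4 should give the pentamethoxy cis-benzylideneindane F4. In this series the C4 methoxy C–H bonds are within reach of the carbene, and site selectivity rests on the far more hydridic C2–H bond. BBr3 (CH2Cl2, −78 °C to rt) then gives the pentaphenol cis-benzylideneindane F5, and TBSCl/imidazole returns to the route at 14.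

3. Step 7. Condensation may be slow and incomplete at a carbonyl that is flanked by two ortho substituents and deactivated by conjugation with the ortho and para hydroxyls. The fallback silylates first and forms the C=N bond with a silyl hydrazine, driven by Si–O bond formation and free of hydrazine itself. It sets out from 10: TBSCl/imidazole gives the penta-O-TBS ketone F6. 1,2-Bis(tert-butyldimethylsilyl)hydrazine with Sc(OTf)3 (cat.) at 60–100 °C should give the N-TBS hydrazone F7. Selective methanolysis of the N–Si bond (MeOH, pyridinium p-toluenesulfonate cat., 0 °C) returns to the route at 12.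

Further compounds
F1 | step 9 | ent-14, (E)-(2R,3S) enantiomer of 14 formed alongside 14 in the racemate | CC(C)(C)[Si](C)(C)Oc1ccc(cc1)/C=C1/c2cc(O[Si](C)(C)C(C)(C)C)cc(O[Si](C)(C)C(C)(C)C)c2[C@H](c2cc(O[Si](C)(C)C(C)(C)C)cc(O[Si](C)(C)C(C)(C)C)c2)[C@@H]1c1ccc(O[Si](C)(C)C(C)(C)C)cc1
F2 | step 8 | hydrazone of ketone 9 (pentamethoxy, either C=N isomer) | COc1ccc(cc1)/C=C(/c1cc(OC)cc(OC)c1C(=NN)c1cc(OC)cc(OC)c1)Cc1ccc(OC)cc1
F3 | step 8 | {2-[(E)-1,3-bis(4-methoxyphenyl)prop-1-en-2-yl]-4,6-dimethoxyphenyl}(3,5-dimethoxyphenyl)diazomethane | COc1ccc(cc1)/C=C(/c1cc(OC)cc(OC)c1C(=[N+]=[N-])c1cc(OC)cc(OC)c1)Cc1ccc(OC)cc1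
F4 | step 8 | (E)-(2S,3R)-3-(3,5-dimethoxyphenyl)-4,6-dimethoxy-1-(4-methoxybenzylidene)-2-(4-methoxyphenyl)-2,3-dihydro-1H-indene | COc1ccc(cc1)/C=C1/c2cc(OC)cc(OC)c2[C@@H](c2cc(OC)cc(OC)c2)[C@H]1c1ccc(OC)cc1
F5 | step 8 | (E)-(2S,3R)-3-(3,5-dihydroxyphenyl)-1-(4-hydroxybenzylidene)-2-(4-hydroxyphenyl)-2,3-dihydro-1H-indene-4,6-diol | Oc1ccc(cc1)/C=C1/c2cc(O)cc(O)c2[C@@H](c2cc(O)cc(O)c2)[C@H]1c1ccc(O)cc1
F6 | step 7 | penta-O-TBS ether of ketone 10 | CC(C)(C)[Si](C)(C)Oc1ccc(cc1)/C=C(/c1cc(O[Si](C)(C)C(C)(C)C)cc(O[Si](C)(C)C(C)(C)C)c1C(=O)c1cc(O[Si](C)(C)C(C)(C)C)cc(O[Si](C)(C)C(C)(C)C)c1)Cc1ccc(O[Si](C)(C)C(C)(C)C)cc1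
F7 | step 7 | N-TBS hydrazone of F6 | CC(C)(C)[Si](C)(C)Oc1ccc(cc1)/C=C(/c1cc(O[Si](C)(C)C(C)(C)C)cc(O[Si](C)(C)C(C)(C)C)c1C(=NN[Si](C)(C)C(C)(C)C)c1cc(O[Si](C)(C)C(C)(C)C)cc(O[Si](C)(C)C(C)(C)C)c1)Cc1ccc(O[Si](C)(C)C(C)(C)C)cc1
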